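**Plan**
- Retrosynthetic cuts, in order: O16–C15 of the lactone (Baeyer–Villiger on a C13-spiro cyclobutanone); the C9–O peroxide bond together with C8=C17 (from a C8=C9 alkene and a C13 hydroperoxide); C9–C11 (cross-coupling); C6–C7 and C5–C10 in one event (intramolecular Diels–Alder, C6–OH coming from C6–B); then C4–CH3, C4–C19 and the C9=C10 alkene on a lactone from the chiral pool.
- Enabling feature: in ring B the C9–O bond and the exocyclic C8=C17 alkene are the allylic transposition of a C8=C9 cyclohexene, and C6 carries a hydroxyl. Ring B is therefore a Diels–Alder retron (diene C7=C8–C9=C10, dienophile C5=C6 bearing boron), and C1–C4 of ring A are the four-atom tether.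
- Forward order: acyclic dienyne, then rings A and B together (step 8), then the C9 side chain, then the 1,2-dioxane (spiro at C9 and C13), and the γ-lactone last.
- Stereochemistry: C2 from the glutamic-acid-derived lactone 1; C4 by enolate alkylation anti to the lactone γ-substituent; C5, C6 and C10 in the cycloaddition; C9 by inversion at an α-epoxide; C13 by catalyst-controlled desymmetrizing Baeyer–Villiger oxidation.

Key step: step 8

Assumption: labdane numbering is used (C19 is the CH2OH on C4, β is the face of the C10 methyl); 1 and 19 are taken as catalogue compounds; which antipode of the acid catalyst in step 19 gives the required C13 centre must be settled by experiment.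

**Route**

Step 1
Reactants: 1 (S)-(5-oxotetrahydrofuran-2-yl)methyl 4-methylbenzenesulfonate
Product: 2 methyl 3-[(2S)-oxiran-2-yl]propanoate
Conditions: NaOMe, MeOH, 0 °C to rt
Reagents that add atoms: sodium methoxide, [Na+].[O-]C
Why: Methanolysis of the lactone frees the C2 alkoxide, which displaces the primary tosylate (intramolecular Williamson epoxide closure); the C2–O bond is not broken, so the configuration is kept.

Step 2
Reactants: 2 methyl 3-[(2S)-oxiran-2-yl]propanoate
Product: 4 (5S)-5-(prop-2-yn-1-yl)dihydrofuran-2(3H)-one, via hydroxy ester 3 (not isolated)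
Conditions: HC≡CH, n-BuLi, THF, −78 °C; BF3·OEt2, −78 °C; then TsOH (cat.), CH2Cl2, rt
Reagents that add atoms: acetylene, C#C
Why: BF3-assisted opening of the terminal epoxide by lithium acetylide at the CH2 carbon tolerates the ester, and the γ-hydroxy ester then lactonizes under acid catalysis; C2 is untouched.

Step 3
Reactants: 4 (5S)-5-(prop-2-yn-1-yl)dihydrofuran-2(3H)-one
Product: 6 (5S)-5-[(2E)-2,4-dimethylpenta-2,4-dien-1-yl]dihydrofuran-2(3H)-one, via alkenylalane 5 (not isolated)
Conditions: Me3Al, Cp2ZrCl2, H2O (1 equiv), CH2Cl2, −30 °C; then 2-bromopropene, Pd(PPh3)4 (cat.), ZnCl2 (cat.), THF, rt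
Reagents that add atoms: trimethylaluminium, C[Al](C)C; 2-bromopropene, CC(Br)=C
Why: Negishi zirconium-catalysed syn-carboalumination puts methyl on the internal alkyne carbon (C10) and aluminium on C9, and palladium-catalysed coupling with retention gives the (E)-diene with C1 trans to C8; the short low-temperature carbometalation should spare the lactone.

Step 4
Reactants: 6 (5S)-5-[(2E)-2,4-dimethylpenta-2,4-dien-1-yl]dihydrofuran-2(3H)-one
Product: 7 3-[(triisopropylsilyloxy)methyl] lactone (3,5-trans isomer drawn)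
Conditions: LiN(i-Pr)2, THF, −78 °C; (i-Pr)3SiOCH2Cl, −78 to −40 °C
Reagents that add atoms: (triisopropylsiloxy)methyl chloride, ClCO[Si](C(C)C)(C(C)C)C(C)C
Why: Lactone enolate alkylation with a reactive chloromethyl ether, expected anti to the γ-substituent; this centre is enolized again in step 5, so both epimers converge.

Step 5
Reactants: 7 3-[(triisopropylsilyloxy)methyl] lactone
Product: 8 3-methyl-3-[(triisopropylsilyloxy)methyl] lactone (CH2OTIPS cis and CH3 trans to the C5 side chain)
Conditions: LiN(i-Pr)2, THF, −78 °C; MeI, DMPU, −78 to −20 °C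
Reagents that add atoms: iodomethane, CI
Why: Second enolate alkylation of a γ-substituted butyrolactone; methyl iodide should approach the planar enolate anti to the γ-substituent, which places CH2OTIPS cis to it and sets the quaternary C4.

Step 6
Reactants: 8 3-methyl-3-[(triisopropylsilyloxy)methyl] lactone
Product: 9 lactol of 8 (anomer mixture)
Conditions: i-Bu2AlH, CH2Cl2, −78 °C
Reagents that add atoms: none
Why: Partial hydride reduction of a lactone stops at the lactol because the tetrahedral aluminium alkoxide is stable at low temperature; no stereocentre of the target is affected.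

Step 7
Reactants: 9 lactol of 8
Product: 10 (3E)-2,4,8-trimethyl-8-[(triisopropylsilyloxy)methyl]deca-1,3-dien-9-yn-6-ol
Conditions: dimethyl (1-diazo-2-oxopropyl)phosphonate, K2CO3, MeOH, 0 °C to rt
Reagents that add atoms: dimethyl (1-diazo-2-oxopropyl)phosphonate, CC(=O)C(=[N+]=[N-])P(=O)(OC)OC
Why: Seyferth–Gilbert homologation with the Ohira–Bestmann reagent acts on the hydroxy-aldehyde form of the lactol and gives the terminal alkyne (C5≡C6); the aldehyde carbon is attached to the quaternary C4, so nothing can epimerize.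

Step 8
Reactants: 10 (3E)-2,4,8-trimethyl-8-[(triisopropylsilyloxy)methyl]deca-1,3-dien-9-yn-6-ol
Product: 13 trans-decalin 2α,6α-diol (4β-CH2OTIPS; 4α,8,10β-trimethyl; C8=C9), via alkenylborane 11 (not isolated), via cycloadduct borane 12 (not isolated)
Conditions: Cy2BH (2.2 equiv), THF, 0 °C to rt; toluene, 80–110 °C; then NaOH, H2O2, 0 °C
Reagents that add atoms: hydrogen peroxide, OO
Why: Proposed new method: dicyclohexylborane converts the C2 hydroxyl into a borinate and adds syn to the terminal alkyne to give the (E)-alkenyl(dialkyl)borane 11, whose vacant boron p orbital lowers the dienophile LUMO so that a thermal intramolecular [4+2] cycloaddition with the C7=C8–C9=C10 diene can follow, and alkaline peroxide then replaces boron by hydroxyl with retention. The closest known reactions are the intermolecular Diels–Alder additions of dialkyl(vinyl)boranes, which are fast and endo selective, and the thermal intramolecular Diels–Alder reaction of 1,7,9-decatrienes; joining them in one flask after alkyne hydroboration is not established. Ring B closes as a cyclohexene (C8=C9) through the new C6–C7 and C5–C10 bonds, and ring A closes in the fused mode as the six-membered ring made of the four-atom tether C1–C4 and the same C5–C10 bond. The (E) geometry of the alkenylborane puts boron trans to C4 and so gives equatorial 6α-boron, the (E) diene geometry puts the C10 methyl inside and C1 outside, the endo position of boron under the diene gives the trans ring fusion (H5 anti to the C10 methyl), and the diene face is selected by a chair tether with the C2 oxygen equatorial, since the other chair would force the C2 oxygen, the C4 methyl and the C10 methyl into a 1,3,5-triaxial array. The step needs hydroboration of the terminal alkyne in preference to the 1,1-disubstituted diene terminus, for which the bulky bis(secondary-alkyl)borane is chosen, and endo over exo closure, which the boron–diene secondary interaction should provide.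

Step 9
Reactants: 13 trans-decalin 2α,6α-diol
Product: 14 2α,6α-bis(tert-butyldimethylsilyl) ether of 13
Conditions: TBSOTf, 2,6-lutidine, CH2Cl2, 0 °C
Reagents that add atoms: tert-butyldimethylsilyl trifluoromethanesulfonate, CC(C)(C)[Si](C)(C)OS(=O)(=O)C(F)(F)F
Why: Silyl triflate silylation is strong enough for the hindered equatorial C6 hydroxyl; no stereocentre changes.

Step 10
Reactants: 14 2α,6α-bis(tert-butyldimethylsilyl) ether
Product: 17 9-ketone (8-methyl; C8 epimers), via alkylborane 15 (not isolated), via secondary alcohol 16 (not isolated)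
Conditions: BH3·SMe2, THF, 0 °C to rt; then N-methylmorpholine N-oxide, (n-Pr4N)RuO4 (cat.), 4 Å MS, CH2Cl2, rt
Reagents that add atoms: N-methylmorpholine N-oxide, C[N+]1([O-])CCOCC1
Why: Hydroboration places boron on the less substituted alkene carbon C9, the amine oxide converts C–B into C–O, and perruthenate oxidizes the alcohol to the ketone in the same flask; the C8 and C9 configurations of 15 and 16 are irrelevant because both carbons become sp2 again.

Step 11
Reactants: 17 9-ketone
Product: 18 C9 enol triflate (C8=C9)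
Conditions: KN(SiMe3)2, THF, −78 °C; PhNTf2, −78 °C to rt
Reagents that add atoms: N-phenylbis(trifluoromethanesulfonimide), O=S(=O)(N(c1ccccc1)S(=O)(=O)C(F)(F)F)C(F)(F)F
Why: Enolate O-triflation; C10 is quaternary, so enolization can only go toward C8 and the tetrasubstituted C8=C9 enol triflate forms regiospecifically.

Step 12
Reactants: 19 3,3-dimethoxycyclobutan-1-one
Product: 20 1-ethenyl-3,3-dimethoxycyclobutan-1-ol
Conditions: CH2=CHMgBr, THF, −78 °C
Reagents that add atoms: vinylmagnesium bromide, C=C[Mg]Br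
Why: Grignard 1,2-addition to the strained ketone at low temperature, which should outrun enolization; the product is achiral.

Step 13
Reactants: 20 1-ethenyl-3,3-dimethoxycyclobutan-1-ol
Product: 21 1-ethenyl-3,3-dimethoxycyclobut-1-ene
Conditions: Burgess reagent (MeO2CN(−)SO2N(+)Et3), benzene, 50 °C
Reagents that add atoms: none
Why: Syn elimination of the tertiary alcohol through its sulfamate (Burgess dehydration); only ring hydrogens are available, so the conjugated 1-vinylcyclobutene is the single alkene that can form.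

Step 14
Reactants: 18 C9 enol triflate; 21 1-ethenyl-3,3-dimethoxycyclobut-1-ene
Product: 23 C9-[2-(3,3-dimethoxycyclobut-1-en-1-yl)ethyl] decalin (C8=C9 kept), via B-alkyl-9-BBN 22 (not isolated)
Conditions: 21, 9-BBN-H, THF, 0 °C to rt; then 18, Pd(dppf)Cl2 (cat.), AsPh3, Cs2CO3, DMF–H2O, 50 °C
Reagents that add atoms: none
Why: 9-BBN should add to the terminal vinyl group of the diene (boron on CH2) and leave the trisubstituted cyclobutene, and B-alkyl Suzuki–Miyaura coupling with the hindered cyclohexenyl triflate then forms the C9–C11 bond; no stereocentre is involved.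

Step 15
Reactants: 23 C9-[2-(3,3-dimethoxycyclobut-1-en-1-yl)ethyl] decalin
Product: 25 C13 tertiary hydroperoxide (3,3-dimethoxycyclobutyl), via silyl peroxide 24 (not isolated)
Conditions: Co(thd)2 (cat.; thd = 2,2,6,6-tetramethylheptane-3,5-dionate), O2 (1 atm), Et3SiH, ClCH2CH2Cl, rt; then K2CO3 (cat.), MeOH, 0 °C
Reagents that add atoms: dioxygen, O=O
Why: Mukaiyama–Isayama hydroperoxidation: hydrogen-atom transfer from a cobalt hydride to C14 gives the tertiary cyclobutyl radical at C13, which traps O2 and is silylated, and methanolysis frees the hydroperoxide; the tetrasubstituted C8=C9 alkene should be too hindered to react, and C13 is not yet a stereocentre because its two ring arms are identical.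

Step 16
Reactants: 25 C13 tertiary hydroperoxide
Product: 27 8α-hydroxy-9β,13-epidioxide (spiro 1,2-dioxane; 8β-methyl), via epoxy hydroperoxide 26 (not isolated)
Conditions: mCPBA, CH2Cl2, −20 to 0 °C; then rt (pyridinium p-toluenesulfonate, cat., if needed)
Reagents that add atoms: 3-chloroperbenzoic acid, OOC(=O)c1cccc(Cl)c1
Why: Peracid epoxidation should occur on the α face, anti to the axial C10 methyl, and the tethered hydroperoxide then opens the epoxide at C9 in the 6-exo mode with inversion (acid-catalysed intramolecular epoxide opening by a hydroperoxide), which places the peroxide oxygen β and C11 α and so sets C9.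

Step 17
Reactants: 27 8α-hydroxy-9β,13-epidioxide
Product: 28 8(17)-ene 9β,13-epidioxide (silyl ethers and ketal intact)
Conditions: SOCl2, pyridine, CH2Cl2, −20 to 0 °C
Reagents that add atoms: none
Why: E2 elimination through the chlorosulfite of an equatorial tertiary alcohol: only the C17 methyl hydrogens can be antiperiplanar and C9 has no hydrogen, so the exocyclic alkene should form.

Step 18
Reactants: 28 8(17)-ene 9β,13-epidioxide
Product: 29 2α,6α,19-triol with C13-spiro cyclobutan-3-one
Conditions: HF (48 % aq.), MeCN, 0 °C to rt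
Reagents that add atoms: water, O
Why: Acidic fluoride cleaves the two secondary TBS ethers and the primary TIPS ether and hydrolyses the dimethyl ketal; the bis-tertiary dialkyl peroxide and the alkene should tolerate these conditions.

Step 19
Reactants: 29 2α,6α,19-triol with C13-spiro cyclobutan-3-one
Product: 30 CNP0262224.1 (target)
Conditions: 3,3'-bis(2,4,6-triisopropylphenyl)-1,1'-binaphthyl-2,2'-diyl hydrogen phosphate (10 mol %; enantiomer as required for 13S), H2O2 (30 % aq.), CHCl3, −40 °C
Reagents that add atoms: hydrogen peroxide, OO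
Why: Catalytic asymmetric Baeyer–Villiger desymmetrization of a prochiral 3,3-disubstituted cyclobutanone: the chiral acid binds the Criegee adduct and selects which of the two diastereotopic CH2 groups migrates, which creates the lactone and sets C13; the alkene and the peroxide are inert to metal-free H2O2.

**Compound list**

1 | (S)-(5-oxotetrahydrofuran-2-yl)methyl 4-methylbenzenesulfonate | Cc1ccc(cc1)S(=O)(=O)OC[C@@H]1CCC(=O)O1 | starting material
2 | methyl 3-[(2S)-oxiran-2-yl]propanoate | COC(=O)CC[C@H]1CO1 | intermediate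
3 | methyl (4S)-4-hydroxyhept-6-ynoate | COC(=O)CC[C@H](O)CC#C | intermediate
4 | (5S)-5-(prop-2-yn-1-yl)dihydrofuran-2(3H)-one | C#CC[C@@H]1CCC(=O)O1 | intermediate
5 | dimethyl{(1E)-2-methyl-3-[(2S)-5-oxotetrahydrofuran-2-yl]prop-1-en-1-yl}alane | C[Al](C)/C=C(\C)C[C@@H]1CCC(=O)O1 | intermediate
6 | (5S)-5-[(2E)-2,4-dimethylpenta-2,4-dien-1-yl]dihydrofuran-2(3H)-one | C=C(C)/C=C(\C)C[C@@H]1CCC(=O)O1 | intermediate
7 | 5-[(2E)-2,4-dimethylpenta-2,4-dien-1-yl]-3-[(triisopropylsilyloxy)methyl]dihydrofuran-2(3H)-one, C5 as in 6, 3,5-trans isomer | CC(C)[Si](C(C)C)(C(C)C)OC[C@@H]1C[C@@H](C/C(C)=C/C(C)=C)OC1=O | intermediate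
8 | 5-[(2E)-2,4-dimethylpenta-2,4-dien-1-yl]-3-methyl-3-[(triisopropylsilyloxy)methyl]dihydrofuran-2(3H)-one, CH2OTIPS cis and CH3 trans to the C5 side chain | C[C@]1(CO[Si](C(C)C)(C(C)C)C(C)C)C[C@@H](C/C(C)=C/C(C)=C)OC1=O | intermediate
9 | lactol of 8 (2-hydroxytetrahydrofuran, anomer mixture) | C[C@]1(CO[Si](C(C)C)(C(C)C)C(C)C)C[C@@H](C/C(C)=C/C(C)=C)OC1O | intermediate
10 | (3E)-2,4,8-trimethyl-8-[(triisopropylsilyloxy)methyl]deca-1,3-dien-9-yn-6-ol, C6 and C8 as in 8 (labdane C2 and C4) | C#C[C@@](C)(CO[Si](C(C)C)(C(C)C)C(C)C)C[C@H](O)C/C(C)=C/C(C)=C | intermediate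
11 | (E)-alkenyl(dicyclohexyl)borane of 10 with the C6 oxygen as dicyclohexylborinate | C1CCCCC1B(C1CCCCC1)/C=C/[C@@](C)(CO[Si](C(C)C)(C(C)C)C(C)C)C[C@H](OB(C1CCCCC1)C1CCCCC1)C/C(C)=C/C(C)=C | intermediate
12 | cycloadduct: trans-decalin with 6α-dicyclohexylboryl, 2α-O-dicyclohexylborinate, C8=C9 | CC=1C[C@H](B(C2CCCCC2)C2CCCCC2)[C@H]3[C@@](C)(CO[Si](C(C)C)(C(C)C)C(C)C)C[C@H](OB(C2CCCCC2)C2CCCCC2)C[C@]3(C)C1 | intermediate
13 | trans-decalin 2α,6α-diol: 4β-(triisopropylsilyloxymethyl), 4α,8,10β-trimethyl, 5α-H, C8=C9 (labdane numbering) | CC=1C[C@H](O)[C@H]2[C@@](C)(CO[Si](C(C)C)(C(C)C)C(C)C)C[C@H](O)C[C@]2(C)C1 | intermediate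
14 | 2α,6α-bis(tert-butyldimethylsilyl) ether of 13 | CC=1C[C@H](O[Si](C)(C)C(C)(C)C)[C@H]2[C@@](C)(CO[Si](C(C)C)(C(C)C)C(C)C)C[C@H](O[Si](C)(C)C(C)(C)C)C[C@]2(C)C1 | intermediate
15 | C9 alkylborane from 14 (C8, C9 isomers) | CC1C[C@H](O[Si](C)(C)C(C)(C)C)[C@H]2[C@@](C)(CO[Si](C(C)C)(C(C)C)C(C)C)C[C@H](O[Si](C)(C)C(C)(C)C)C[C@]2(C)C1B | intermediate
16 | C9 secondary alcohol from 15 (C8, C9 isomers) | CC1C[C@H](O[Si](C)(C)C(C)(C)C)[C@H]2[C@@](C)(CO[Si](C(C)C)(C(C)C)C(C)C)C[C@H](O[Si](C)(C)C(C)(C)C)C[C@]2(C)C1O | intermediate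
17 | 9-ketone, 8-methyl (C8 epimers) | CC1C[C@H](O[Si](C)(C)C(C)(C)C)[C@H]2[C@@](C)(CO[Si](C(C)C)(C(C)C)C(C)C)C[C@H](O[Si](C)(C)C(C)(C)C)C[C@]2(C)C1=O | intermediate
18 | C9 enol triflate, C8=C9 | CC=1C[C@H](O[Si](C)(C)C(C)(C)C)[C@H]2[C@@](C)(CO[Si](C(C)C)(C(C)C)C(C)C)C[C@H](O[Si](C)(C)C(C)(C)C)C[C@]2(C)C1OS(=O)(=O)C(F)(F)F | intermediate
19 | 3,3-dimethoxycyclobutan-1-one | COC1(OC)CC(=O)C1 | starting material
20 | 1-ethenyl-3,3-dimethoxycyclobutan-1-ol | C=CC1(O)CC(OC)(OC)C1 | intermediate
21 | 1-ethenyl-3,3-dimethoxycyclobut-1-ene | C=CC1=CC(OC)(OC)C1 | intermediate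
22 | 9-[2-(3,3-dimethoxycyclobut-1-en-1-yl)ethyl]-9-borabicyclo[3.3.1]nonane | COC1(OC)CC(CCB2C3CCCC2CCC3)=C1 | intermediate
23 | decalin 14-type core with C9-[2-(3,3-dimethoxycyclobut-1-en-1-yl)ethyl], C8=C9 | CC=1C[C@H](O[Si](C)(C)C(C)(C)C)[C@H]2[C@@](C)(CO[Si](C(C)C)(C(C)C)C(C)C)C[C@H](O[Si](C)(C)C(C)(C)C)C[C@]2(C)C1CCC1=CC(OC)(OC)C1 | intermediate
24 | C13 triethylsilyl peroxide (1-alkyl-3,3-dimethoxycyclobutyl) | CC=1C[C@H](O[Si](C)(C)C(C)(C)C)[C@H]2[C@@](C)(CO[Si](C(C)C)(C(C)C)C(C)C)C[C@H](O[Si](C)(C)C(C)(C)C)C[C@]2(C)C1CCC1(OO[Si](CC)(CC)CC)CC(OC)(OC)C1 | intermediate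
25 | C13 hydroperoxide (1-alkyl-3,3-dimethoxycyclobutyl hydroperoxide), C8=C9 | CC=1C[C@H](O[Si](C)(C)C(C)(C)C)[C@H]2[C@@](C)(CO[Si](C(C)C)(C(C)C)C(C)C)C[C@H](O[Si](C)(C)C(C)(C)C)C[C@]2(C)C1CCC1(OO)CC(OC)(OC)C1 | intermediate
26 | 8α,9α-epoxide of 25 | C[C@@]12C[C@H](O[Si](C)(C)C(C)(C)C)[C@H]3[C@@](C)(CO[Si](C(C)C)(C(C)C)C(C)C)C[C@H](O[Si](C)(C)C(C)(C)C)C[C@]3(C)[C@@]1(O2)CCC1(OO)CC(OC)(OC)C1 | intermediate
27 | 8α-hydroxy-8β-methyl-9β,13-epidioxide (spiro 1,2-dioxane, C11 on the α face; C13 spiro to 3,3-dimethoxycyclobutane) | C[C@@]1(O)C[C@H](O[Si](C)(C)C(C)(C)C)[C@H]2[C@@](C)(CO[Si](C(C)C)(C(C)C)C(C)C)C[C@H](O[Si](C)(C)C(C)(C)C)C[C@]2(C)[C@]13CCC4(CC(OC)(OC)C4)OO3 | intermediate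
28 | 8(17)-ene 9β,13-epidioxide, 2α,6α-bis-TBS, 19-TIPS, dimethyl ketal | C=C1C[C@H](O[Si](C)(C)C(C)(C)C)[C@H]2[C@@](C)(CO[Si](C(C)C)(C(C)C)C(C)C)C[C@H](O[Si](C)(C)C(C)(C)C)C[C@]2(C)[C@]13CCC4(CC(OC)(OC)C4)OO3 | intermediate
29 | 2α,6α,19-trihydroxy-8(17)-ene 9β,13-epidioxide with C13 spiro to cyclobutan-3-one | C=C1C[C@H](O)[C@H]2[C@@](C)(CO)C[C@H](O)C[C@]2(C)[C@]13CCC4(CC(=O)C4)OO3 | intermediate
30 | CNP0262224.1: 2α,6α,19-trihydroxy-9β,13-epidioxylabd-8(17)-en-15,16-olide, C13 as in the given structure | C=C1C[C@H](O)[C@H]2[C@@](C)(CO)C[C@H](O)C[C@]2(C)[C@]12CC[C@]1(COC(=O)C1)OO2 | target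

**Summary**

Total step count: 19. Longest linear sequence: 17 steps (steps 1–11 and 14–19); steps 12 and 13 make the side-chain fragment.

Steps most likely to fail:

1. Step 8 (proposed new method). The dialkylborane may also hydroborate the diene terminus, the cycloaddition may be slow because the C10 methyl sits inside the diene, and endo selectivity may erode at the temperature required. The fallback uses known chemistry, sets out from lactol 9 and comes back to the route at diol 13. A Henry addition of nitromethane (KOt-Bu cat., THF) gives the nitro diol F1. Ac2O, DMAP and Et3N give the bis-acetate F2, which loses acetic acid in the same flask to the (E)-nitroalkene 2-O-acetate F3. A thermal intramolecular Diels–Alder reaction (toluene, 80–110 °C; nitro-activated 1,7,9-decatrienes are known to close through the endo-nitro, trans-fused transition state) gives the 6α-nitro decalin acetate F4. An oxidative Nef reaction (KOt-Bu, then dimethyldioxirane) gives the 6-ketone F5, SmI2, H2O and Et3N reduce it to the equatorial 6α-alcohol 2-acetate F6, and K2CO3 in MeOH removes the acetate to give 13.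

2. Step 16. The protonated epoxide may open at C8 (seven-membered mode, favoured by trans-diaxial opening), ionize to a C9 cation with loss of the inversion pathway or a skeletal shift, or the cyclobutyl hydroperoxide may rearrange under acid.

3. Step 19. The catalyst may discriminate poorly between the two CH2 groups at a remote, fully substituted prochiral centre, or the substrate bias may be mismatched. The fallback sets out from 29 and gives 30 directly: an enzymatic Baeyer–Villiger oxidation with a panel of Baeyer–Villiger monooxygenases (cyclohexanone-monooxygenase type, NADPH recycling, O2, buffer), in which the enzyme pocket chooses the migrating group; no new compound is made.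

Further compounds
F1 | step 8 | nitro diol: Henry adduct of 9 with nitromethane (C5 carbinol epimers) | [O-][N+](=O)CC(O)[C@@](C)(CO[Si](C(C)C)(C(C)C)C(C)C)C[C@H](O)C/C(C)=C/C(C)=C
F2 | step 8 | bis-acetate of F1 | [O-][N+](=O)CC(OC(C)=O)[C@@](C)(CO[Si](C(C)C)(C(C)C)C(C)C)C[C@H](OC(C)=O)C/C(C)=C/C(C)=C
F3 | step 8 | (E)-nitroalkene 2-O-acetate (nitro-decatriene) | [O-][N+](=O)/C=C/[C@@](C)(CO[Si](C(C)C)(C(C)C)C(C)C)C[C@H](OC(C)=O)C/C(C)=C/C(C)=C
F4 | step 8 | 6α-nitro trans-decalin 2α-acetate, C8=C9 | CC=1C[C@H]([N+](=O)[O-])[C@H]2[C@@](C)(CO[Si](C(C)C)(C(C)C)C(C)C)C[C@H](OC(C)=O)C[C@]2(C)C1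
F5 | step 8 | 6-ketone 2α-acetate, C8=C9 | CC=1CC(=O)[C@H]2[C@@](C)(CO[Si](C(C)C)(C(C)C)C(C)C)C[C@H](OC(C)=O)C[C@]2(C)C1
F6 | step 8 | 6α-alcohol 2α-acetate, C8=C9 | CC=1C[C@H](O)[C@H]2[C@@](C)(CO[Si](C(C)C)(C(C)C)C(C)C)C[C@H](OC(C)=O)C[C@]2(C)C1
F0 | step 19 | none | none
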